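## Analysis of the target

Target 20 is a phenol whose benzene ring is pentasubstituted: with the arene numbered C1' (OH), C2' (Br), C3' (CH3), C4' (Br), C5' (H) and C6', the last carbon is bonded to C2 of a (1S,2R,5R)-1,2-dimethylbicyclo[3.1.0]hexane. The carbocycle is a cyclopentane (C1–C5) cis-fused to a cyclopropane (C1, C5, C6); C1 and C2 are adjacent quaternary carbons, each with a methyl group, and C5 is a methine. The three stereocentres are contiguous: the aryl group on C2 lies on the same face of the five-membered ring as the cyclopropane methylene C6, and the two methyl groups are cis to each other on the opposite face. The sensitive element is the cyclopropane next to the benzylic quaternary carbon C2 with a free hydroxyl ortho to it, because protic or Lewis acids can open the three-membered ring and let the phenol oxygen close onto the cation; the late steps must therefore stay neutral or basic. The difficulty lies in the two vicinal quaternary carbons with defined relative and absolute configuration, and in the crowded C2–C6' bond, which arylation of a preformed tertiary centre would make poorly. The plan rests on the pattern around C6': its neighbour C1' bears oxygen and C4', para to that oxygen, bears bromine. Ring C1'–C6' can therefore be grown on C2 from a 2-oxygenated diene (C6', C1' and the methylene termini C5' and C2') and a four-carbon ynoate (C3' with its methyl, C4' with an ester), the ester later being exchanged for bromine and the hydroxyl directing the second bromine to C2'.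

## Retrosynthetic reasoning

**20 to 19.** The two C–Br bonds are cut first. C4'–Br is traced back to a C4'–carboxyl bond and C2'–Br to C2'–H, which leads to hydroxy acid 19. A carboxyl para to a phenol is replaced by bromine through ipso attack and decarboxylation, and the single free ortho position is brominated in the same operation. Both halogens therefore arrive last, and no earlier step has to tolerate aryl bromides. The forward reaction has to be buffered so that no acid reaches the cyclopropane.

**19 to 18 to 17.** The two O–CH3 bonds (ester and aryl ether) are restored to give 18; the methyl groups carry the oxygen functions through the diene and cycloaddition stages and are removed together by a thiolate under basic conditions. Arene 18 is then traced to cyclohexa-1,4-diene 17 by adding back the hydrogens on C2' and C5'.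

**17 to 15 and 16.** The ring bonds C2'–C3' and C4'–C5' are cut, which divides 17 into diene 15 and ynoate 16. The cut is placed here because it makes no bond at the crowded C2–C6' junction, and because the donor oxygen on C1' fixes the orientation of the ester (to C4') and the methyl (to C3'). The forward reaction must be regioselective and must keep the acid-sensitive enol ether intact.

**15 to 11 and 12.** The central C–C bond of the diene (the future C6'–C1' bond) is cut. This is an sp2–sp2 cross-coupling between alkenyl triflate 11 and the metalated vinyl ether 14, which is made in the flask from 12 by way of 13. Both partners are simple, and the coupling creates no stereocentre.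

**11 to 10 to 8 to 6.** Triflate 11 comes from methyl ketone 10, which can enolise in one direction only. The C–CH3 bond of 10 is cut to acid 8 and a methyl organometallic, the addition passing by way of diolate 9, and 8 is the oxidation product of primary alcohol 6 by way of aldehyde 7. The carbinol carbon of 6 is thus the future C6'.

**6 to 5.** The cyclopropane bonds C1–C6 and C5–C6 are cut, leaving cyclopentene 5. The hydroxymethyl group on C2 is both the carbon that becomes C6' and the group that guides the zinc carbenoid, so the methylene is delivered to the face that later carries the aryl group. This sets C1 and C5 relative to C2.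

**5 to 3 to 2.** The C2–CH2OH bond is cut by a [2,3]-sigmatropic shift of lithiated ether 4, formed from stannane 3. The shift turns the C–O stereocentre of 2 into the quaternary carbon C2 and moves the double bond to where the cyclopropane is needed. Stannane 3 is the O-alkylation product of 2.

**2 to 1.** The carbinol stereocentre of 2 is traced to the carbonyl of enone 1 by enantioselective, catalyst-controlled hydride reduction. This is the only step in which a catalyst sets absolute configuration; all other stereocentres descend from it.

## Alternatives that were turned down

Alternative 1: carbonylative [2+2+1] assembly of the bicyclic core.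
- Disconnection: the cyclopentane bonds C1–C2, C2–C3 and C4–C5 are cut, with C2 at the oxidation level of a ketone.
- Forward key step: a cobalt-mediated Pauson–Khand reaction joins 1-methylcyclopropene A1 with ethynyltrimethylsilane A2 to give (1S,5S)-1-methyl-3-(trimethylsilyl)bicyclo[3.1.0]hex-3-en-2-one A3.
- For: it reaches the cis-fused core in one step from very small building blocks. The strained alkene A1 is a reactive partner, and the silyl group of A2 steers the alkyne orientation. On convergence and step count to the bicycle it is stronger than the chosen route.
- Against: C2 arrives in A3 as a carbonyl carbon. It must then be turned into a quaternary carbon with methyl and aryl, aryl cis to C6; adding an aryl metal and replacing the resulting tertiary hydroxyl by methyl would pass through a cyclopropylcarbinyl, benzylic cation that rearranges. The methyl-bearing carbon of A1 must also bond at the more hindered position next to the carbonyl. A1 is an achiral gas, so A3 would be racemic without a chiral promoter. The silyl group that A2 brings in and the ring alkene of A3 still have to be removed.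
- Comparison: the chosen route spends more steps on the bicycle, but it fixes C2 with its configuration by a stereospecific sigmatropic shift before the ring system is complete, and never makes a bond to C2 afterwards.

Alternative 2: photochemical ring contraction of a cyclohexadiene.
- Disconnection: the bonds C4–C5 and C1–C6 of the bicycle are cut and C4–C6 is restored, which unfolds the bicycle into a cyclohexa-1,4-diene whose ring methylene becomes C6.
- Forward key step: triplet-sensitised di-π-methane rearrangement of 2-[(1R)-1,2-dimethylcyclohexa-2,5-dien-1-yl]-1-methoxy-5-methylbenzene A4 to 2-[(1S,2R,5S)-1,2-dimethylbicyclo[3.1.0]hex-3-en-2-yl]-1-methoxy-5-methylbenzene A5.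
- For: the arene and the C2 quaternary carbon are present in A4 from the start, and one photochemical step forms both the cyclopentene and the cyclopropane of A5. It is clearly shorter, and its end-game (alkene reduction, ether cleavage, double bromination to 20) is as simple as that of the chosen route.
- Against: three selectivities are left to the excited state. The diradical must open so that the methyl-bearing carbon ends in the cyclopropane. The methylene must end on the aryl face, although methyl and aryl on the single stereocentre of A4 give little bias. The aryl group can itself bridge to a vinyl group and migrate. A4 also needs an enantioselective synthesis of its quaternary carbon, and the vinylcyclopropane alkene of A5 must be reduced without ring opening.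
- Comparison: the chosen route is longer, but every stereocentre is set by a closed-shell, stereospecific event (suprafacial shift, directed carbenoid delivery), so it does not depend on how a diradical partitions.

Alternative 3: gold-catalysed enyne cyclisation with oxidation of the carbene.
- Disconnection: the bonds C1–C5 and C1–C6 are cut to a 1,6-enyne, with the C1 methyl traced back to a formyl group.
- Forward key step: a cationic monovalent gold catalyst activates the alkyne of 1-methoxy-5-methyl-2-[(3R)-3-methylhept-6-en-1-yn-3-yl]benzene A6. The alkene adds in a 5-exo-dig sense, and a sulfoxide oxidant converts the exocyclic gold carbene into the aldehyde (1R,2S,5R)-2-(2-methoxy-4-methylphenyl)-2-methylbicyclo[3.1.0]hexane-1-carbaldehyde A7.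
- For: both rings of A7 form in one mild catalytic step, the arene is already in place in A6, and the C1 substituent arrives on the right carbon. On ring construction it is as strong as the chosen route, and shorter.
- Against: C1 and C5 are set relative to C2 in a transition state that must tell aryl from methyl on the propargylic quaternary carbon, so diastereoselectivity is uncertain. The electron-rich anisole ring can attack the activated alkyne or the carbene. A6 needs an enantioselective synthesis of an aryl, methyl, alkynyl quaternary centre. The formyl group of A7 must be deoxygenated to methyl at a neopentyl cyclopropyl position without radical or cationic ring opening.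
- Comparison: the chosen route builds the arene last, so it never has to discriminate aryl from methyl, and the carbon that becomes C6' doubles as the directing group for the cyclopropanation.

Key step: step 9

Remark on the chemistry: the (R)-oxazaborolidine is assumed to give the (S)-alcohol 2, the methyl-bearing alkene carbon acting as the large group of the ketone; were the sense opposite, the enantiomeric catalyst would be used.
Salts formed from a numbered compound by deprotonation alone (alkoxides, enolates, phenoxides, carboxylates) are not numbered separately.

## Route

Step 1
Reactants: 1 2,3-dimethylcyclopent-2-en-1-one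
Product: 2 (1S)-2,3-dimethylcyclopent-2-en-1-ol
Conditions: (R)-2-methyl-CBS-oxazaborolidine (10 mol %), BH3·SMe2, THF, −20 °C; MeOH quench, aq. work-up
Reagents that add atoms: none
Why: CBS reduction: the oxazaborolidine–borane complex binds the carbonyl oxygen anti to the substituted alkene side and delivers hydride to one face, which should give the S carbinol; the tetrasubstituted alkene is too hindered for hydroboration to compete.

Step 2
Reactants: 2 (1S)-2,3-dimethylcyclopent-2-en-1-ol
Product: 3 tributyl({[(1S)-2,3-dimethylcyclopent-2-en-1-yl]oxy}methyl)stannane
Conditions: KH, THF, 0 °C; Bu3SnCH2I, 0 °C to rt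
Reagents that add atoms: (iodomethyl)tributylstannane, CCCC[Sn](CCCC)(CCCC)CI
Why: Williamson etherification of the potassium alkoxide with a primary iodide gives the stannylmethyl ether required for the Wittig–Still rearrangement; the stereocentre is not touched.

Step 3
Reactants: 3 tributyl({[(1S)-2,3-dimethylcyclopent-2-en-1-yl]oxy}methyl)stannane
Product: 5 [(1R)-1,2-dimethylcyclopent-2-en-1-yl]methanol, via lithiomethyl ether 4 (not isolated)
Conditions: n-BuLi, THF, −78 to −40 °C; aq. NH4Cl
Reagents that add atoms: none
Why: Tin–lithium exchange gives the unstabilised α-alkoxymethyllithium 4, which undergoes the [2,3]-Wittig shift (Wittig–Still variant). In the five-membered ring the shift can only be suprafacial, so the CH2O group is delivered to the methyl-bearing alkene carbon on the face that carried oxygen; this sets the quaternary centre (future C2) as R and moves the alkene into position for the cyclopropane.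

Step 4
Reactants: 5 [(1R)-1,2-dimethylcyclopent-2-en-1-yl]methanol
Product: 6 [(1S,2R,5R)-1,2-dimethylbicyclo[3.1.0]hexan-2-yl]methanol
Conditions: Et2Zn (2.5 equiv), CH2I2 (5 equiv), CH2Cl2, 0 °C to rt
Reagents that add atoms: diiodomethane, ICI
Why: Hydroxyl-directed Simmons–Smith cyclopropanation (Furukawa conditions): the zinc alkoxide of the homoallylic alcohol carries the iodomethylzinc carbenoid to the alkene face syn to the CH2O group, which sets C1 (S) and C5 (R) with C6 cis to the carbinol carbon. Methylene transfer is stereospecific and the cis ring fusion follows from the ring size.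

Step 5
Reactants: 6 [(1S,2R,5R)-1,2-dimethylbicyclo[3.1.0]hexan-2-yl]methanol
Product: 8 (1S,2R,5R)-1,2-dimethylbicyclo[3.1.0]hexane-2-carboxylic acid, via aldehyde 7 (not isolated)
Conditions: TEMPO (10 mol %), NaClO2, NaOCl (cat.), MeCN, pH 6.7 phosphate buffer, 35 °C
Reagents that add atoms: sodium chlorite, [Na+].[O-]Cl=O
Why: Nitroxyl-catalysed oxidation with chlorite as terminal oxidant takes the primary alcohol through aldehyde 7 to the acid under buffered, near-neutral conditions that leave the cyclopropane alone; the α-carbon is quaternary, so nothing can epimerise.

Step 6
Reactants: 8 (1S,2R,5R)-1,2-dimethylbicyclo[3.1.0]hexane-2-carboxylic acid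
Product: 10 1-[(1S,2R,5R)-1,2-dimethylbicyclo[3.1.0]hexan-2-yl]ethan-1-one, via dilithium diolate 9 (not isolated)
Conditions: MeLi (2.5 equiv), Et2O, 0 °C to rt; inverse quench into cold aq. NH4Cl
Reagents that add atoms: methyllithium, [Li]C
Why: Addition of methyllithium to the lithium carboxylate gives the dilithium gem-diolate 9, which resists further addition and releases the methyl ketone only on hydrolysis (the classical conversion of an acid into a methyl ketone, favoured by the α-quaternary carbon).

Step 7
Reactants: 10 1-[(1S,2R,5R)-1,2-dimethylbicyclo[3.1.0]hexan-2-yl]ethan-1-one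
Product: 11 1-[(1S,2R,5R)-1,2-dimethylbicyclo[3.1.0]hexan-2-yl]ethenyl trifluoromethanesulfonate
Conditions: KN(SiMe3)2, THF, −78 °C; PhNTf2, −78 to 0 °C
Reagents that add atoms: N-phenylbis(trifluoromethanesulfonimide), O=S(=O)(N(c1ccccc1)S(=O)(=O)C(F)(F)F)C(F)(F)F
Why: The ketone can enolise only toward its methyl group, so O-triflation of the potassium enolate gives a single alkenyl triflate, as with other tert-alkyl methyl ketones.

Step 8
Reactants: 11 1-[(1S,2R,5R)-1,2-dimethylbicyclo[3.1.0]hexan-2-yl]ethenyl trifluoromethanesulfonate; 12 methoxyethene (methyl vinyl ether)
Product: 15 (1S,2R,5R)-2-(3-methoxybuta-1,3-dien-2-yl)-1,2-dimethylbicyclo[3.1.0]hexane, via 1-methoxyvinyllithium 13 (not isolated), via 1-methoxyvinylzinc chloride 14 (not isolated)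
Conditions: 12, t-BuLi, THF, −78 to 0 °C; ZnCl2, 0 °C; then 11, Pd(PPh3)4 (5 mol %), THF, rt to 45 °C; aq. NaHCO3 work-up, Et3N-deactivated silica
Reagents that add atoms: none
Why: α-Lithiation of the vinyl ether and transmetalation to zinc give 14, which undergoes Negishi cross-coupling with the alkenyl triflate under zerovalent palladium catalysis (oxidative addition, transmetalation, reductive elimination). Organozinc reagents cope with the hindered neopentyl-type electrophile, and the lithium chloride formed in the flask assists coupling of the triflate.

Step 9
Reactants: 15 (1S,2R,5R)-2-(3-methoxybuta-1,3-dien-2-yl)-1,2-dimethylbicyclo[3.1.0]hexane; 16 methyl but-2-ynoate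
Product: 17 methyl 5-[(1S,2R,5R)-1,2-dimethylbicyclo[3.1.0]hexan-2-yl]-4-methoxy-2-methylcyclohexa-1,4-diene-1-carboxylate
Conditions: 16 (5 equiv), BHT (cat.), toluene, 150 °C, sealed base-washed tube
Reagents that add atoms: none
Why: Thermal Diels–Alder reaction of an electron-rich 2-alkoxydiene with an alkynoate, the known benzannulation type in which 2-alkoxy- and 2-silyloxybuta-1,3-dienes add to propiolate and butynoate esters. The diene reacts through its s-cis rotamer, which the tertiary alkyl group on the internal carbon favours by destabilising the s-trans form, and the two σ-bonds C2'–C3' and C4'–C5' form in one concerted, asynchronous, suprafacial [4+2] event. The six-membered ring is thus closed by intermolecular cycloaddition of the four diene carbons onto the two alkyne carbons, not by a stepwise cyclisation, and it emerges as a cyclohexa-1,4-diene one oxidation level below the arene. No stereocentre is created (both new sp3 carbons are methylenes), and C1, C2 and C5 take no part, so nothing can epimerise. The step needs regioselectivity: the methoxy group raises the HOMO coefficient at its adjacent CH2 terminus, which bonds to the electron-poor β-carbon of 16 (the carbon bearing methyl), so that ester and methoxy end up 1,4 and methyl and methoxy 1,3. The alkyl group on the other internal carbon pushes weakly in the opposite sense but is the poorer donor, so the orientation shown should prevail, and a regioisomer would be separable after aromatisation. Chemoselectivity is secured because the non-conjugated product cannot react as a diene and because no bond has to be made at the crowded C2–C6' junction.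

Step 10
Reactants: 17 methyl 5-[(1S,2R,5R)-1,2-dimethylbicyclo[3.1.0]hexan-2-yl]-4-methoxy-2-methylcyclohexa-1,4-diene-1-carboxylate
Product: 18 methyl 5-[(1S,2R,5R)-1,2-dimethylbicyclo[3.1.0]hexan-2-yl]-4-methoxy-2-methylbenzoate
Conditions: DDQ (1.1 equiv), dry toluene, 0 °C to rt
Reagents that add atoms: none
Why: DDQ abstracts hydride from a doubly allylic CH2 of the cyclohexa-1,4-diene and loss of a proton gives the benzene ring (dehydrogenative aromatisation); the ester-bearing arene and the cyclopropane are not oxidised at room temperature.

Step 11
Reactants: 18 methyl 5-[(1S,2R,5R)-1,2-dimethylbicyclo[3.1.0]hexan-2-yl]-4-methoxy-2-methylbenzoate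
Product: 19 5-[(1S,2R,5R)-1,2-dimethylbicyclo[3.1.0]hexan-2-yl]-4-hydroxy-2-methylbenzoic acid
Conditions: NaSEt (8 equiv), DMF, 140 °C; then cold aq. citric acid to pH 4
Reagents that add atoms: none
Why: Ethanethiolate cleaves the methyl ester and the aryl methyl ether by SN2 attack at the methyl carbons; the basic, acid-free medium suits the cyclopropane, which boron or aluminium halides would open. Partial loss of the carboxyl group at this temperature would do no harm, since the para position is brominated in the next step in either case.

Step 12
Reactants: 19 5-[(1S,2R,5R)-1,2-dimethylbicyclo[3.1.0]hexan-2-yl]-4-hydroxy-2-methylbenzoic acid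
Product: 20 2,4-dibromo-6-[(1S,2R,5R)-1,2-dimethylbicyclo[3.1.0]hexan-2-yl]-3-methylphenol
Conditions: Br2 (2.05 equiv), NaHCO3 (6 equiv), MeCN/H2O, 0 °C; aq. Na2S2O3
Reagents that add atoms: bromine, BrBr
Why: Electrophilic aromatic bromination of the phenoxide: ipso attack at C4', para to oxygen, is followed by decarboxylation of the dienone (bromodecarboxylation of a 4-hydroxybenzoic acid), and the only free ortho position C2' takes the second bromine. Bicarbonate removes the hydrogen bromide, so the cyclopropane should not be opened.

## Compound list

1 | 2,3-dimethylcyclopent-2-en-1-one | CC1=C(C)C(=O)CC1 | starting material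
2 | (1S)-2,3-dimethylcyclopent-2-en-1-ol | O[C@H]1CCC(C)=C1C | intermediate
3 | tributyl({[(1S)-2,3-dimethylcyclopent-2-en-1-yl]oxy}methyl)stannane | CCCC[Sn](CCCC)(CCCC)CO[C@H]1CCC(C)=C1C | intermediate
4 | ({[(1S)-2,3-dimethylcyclopent-2-en-1-yl]oxy}methyl)lithium | [Li]CO[C@H]1CCC(C)=C1C | intermediate (not isolated)
5 | [(1R)-1,2-dimethylcyclopent-2-en-1-yl]methanol | OC[C@]1(C)CCC=C1C | intermediate
6 | [(1S,2R,5R)-1,2-dimethylbicyclo[3.1.0]hexan-2-yl]methanol | OC[C@]1(C)CC[C@@H]2C[C@@]21C | intermediate
7 | (1S,2R,5R)-1,2-dimethylbicyclo[3.1.0]hexane-2-carbaldehyde | O=C[C@]1(C)CC[C@@H]2C[C@@]21C | intermediate (not isolated)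
8 | (1S,2R,5R)-1,2-dimethylbicyclo[3.1.0]hexane-2-carboxylic acid | OC(=O)[C@]1(C)CC[C@@H]2C[C@@]21C | intermediate
9 | dilithium 1-[(1S,2R,5R)-1,2-dimethylbicyclo[3.1.0]hexan-2-yl]ethane-1,1-bis(olate) | [Li]OC(C)(O[Li])[C@]1(C)CC[C@@H]2C[C@@]21C | intermediate (not isolated)
10 | 1-[(1S,2R,5R)-1,2-dimethylbicyclo[3.1.0]hexan-2-yl]ethan-1-one | CC(=O)[C@]1(C)CC[C@@H]2C[C@@]21C | intermediate
11 | 1-[(1S,2R,5R)-1,2-dimethylbicyclo[3.1.0]hexan-2-yl]ethenyl trifluoromethanesulfonate | C=C(OS(=O)(=O)C(F)(F)F)[C@]1(C)CC[C@@H]2C[C@@]21C | intermediate
12 | methoxyethene (methyl vinyl ether) | C=COC | starting material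
13 | (1-methoxyethenyl)lithium | [Li]C(=C)OC | intermediate (not isolated)
14 | chlorido(1-methoxyethenyl)zinc | Cl[Zn]C(=C)OC | intermediate (not isolated)
15 | (1S,2R,5R)-2-(3-methoxybuta-1,3-dien-2-yl)-1,2-dimethylbicyclo[3.1.0]hexane | C=C(OC)C(=C)[C@]1(C)CC[C@@H]2C[C@@]21C | intermediate
16 | methyl but-2-ynoate | CC#CC(=O)OC | starting material
17 | methyl 5-[(1S,2R,5R)-1,2-dimethylbicyclo[3.1.0]hexan-2-yl]-4-methoxy-2-methylcyclohexa-1,4-diene-1-carboxylate | COC(=O)C1=C(C)CC(OC)=C(C1)[C@]2(C)CC[C@@H]3C[C@@]32C | intermediate
18 | methyl 5-[(1S,2R,5R)-1,2-dimethylbicyclo[3.1.0]hexan-2-yl]-4-methoxy-2-methylbenzoate | COC(=O)c1cc(c(OC)cc1C)[C@]2(C)CC[C@@H]3C[C@@]32C | intermediate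
19 | 5-[(1S,2R,5R)-1,2-dimethylbicyclo[3.1.0]hexan-2-yl]-4-hydroxy-2-methylbenzoic acid | OC(=O)c1cc(c(O)cc1C)[C@]2(C)CC[C@@H]3C[C@@]32C | intermediate
20 | 2,4-dibromo-6-[(1S,2R,5R)-1,2-dimethylbicyclo[3.1.0]hexan-2-yl]-3-methylphenol | Cc1c(Br)cc([C@]2(C)CC[C@@H]3C[C@@]32C)c(O)c1Br | target

## Step count and least certain steps

Total step count: 12. Longest linear sequence: 12 steps (1 to 20); 12 and 16 enter as purchased reagents.

**Step 9 (key step).** The cycloaddition may be slow, because a β-methyl ynoate is a weakly activated dienophile, while the enol ether diene hydrolyses or polymerises on long heating. Regioselectivity may also erode, because the alkyl group on the diene opposes the methoxy group. Fallback: the dienophile is changed to the more reactive allenic ester methyl buta-2,3-dienoate (C=C=CC(=O)OC), which reacts at its conjugated double bond well below 150 °C with the same polarisation. From 15 this gives methyl 5-[(1S,2R,5R)-1,2-dimethylbicyclo[3.1.0]hexan-2-yl]-4-methoxy-2-methylidenecyclohex-4-ene-1-carboxylate F1 (mixture at the ester-bearing carbon). Treatment with DBU moves the exocyclic double bond into conjugation with the ester and returns the route to 17; any 1,3-diene isomer formed alongside is aromatised to 18 by the same DDQ step.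

**Step 3.** A [1,2]-shift through a radical pair may compete with the [2,3]-shift, and the [2,3]-shift itself may be slow, because the new bond is made at a fully substituted alkene carbon and creates a quaternary centre. Fallback: the quaternary carbon is made by copper-mediated anti-SN2' substitution instead of a sigmatropic shift. Starting again from 1, reduction with the (S)-oxazaborolidine gives (1R)-2,3-dimethylcyclopent-2-en-1-ol F2, which is esterified with pyridine-2-carboxylic acid (DCC, DMAP) to (1R)-2,3-dimethylcyclopent-2-en-1-yl pyridine-2-carboxylate F3. Reaction with (i-PrO)Me2SiCH2MgCl and CuBr·SMe2 in THF delivers the silylmethyl group anti to the leaving group at the γ-carbon and gives {[(1R)-1,2-dimethylcyclopent-2-en-1-yl]methyl}(dimethyl)(propan-2-yloxy)silane F4. Tamao–Fleming oxidation (H2O2, KF, KHCO3) then returns the route to 5.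

**Step 4.** Facial selectivity may be poor, because the directing hydroxyl is homoallylic and the two groups on the allylic quaternary carbon (CH3 and CH2OH) differ little in size, so undirected methylene transfer to the other face can compete. Fallback: the methylene carbon is delivered through a covalent tether. Alcohol 5 is acylated with glyoxylic acid chloride p-toluenesulfonylhydrazone (PhNMe2, then Et3N) to [(1R)-1,2-dimethylcyclopent-2-en-1-yl]methyl 2-diazoacetate F5. Rh2(OAc)4 in dilute CH2Cl2 gives, by intramolecular cyclopropanation that can only reach the face carrying the CH2O group, the δ-lactone of 6-endo-carboxy-2-(hydroxymethyl)-1,2-dimethylbicyclo[3.1.0]hexane F6. Reduction with i-Bu2AlH at −78 °C gives the corresponding lactol F7, and its open hydroxy aldehyde form is decarbonylated with stoichiometric RhCl(PPh3)3 in hot toluene, which returns the route to 6.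

**Step 8.** Oxidative addition and transmetalation may be slow at the hindered triflate, with reduction of the triflate or decay of the organozinc reagent as competing processes, and the product enol ether may hydrolyse on isolation. Fallback: the C–C bond is made by carbonyl addition instead of cross-coupling. From 10, addition of 13 in the presence of CeCl3 (THF, −78 °C) gives 2-[(1S,2R,5R)-1,2-dimethylbicyclo[3.1.0]hexan-2-yl]-3-methoxybut-3-en-2-ol F8 (mixture at the carbinol carbon). Syn-elimination with the Burgess reagent, for which only the methyl group offers β-hydrogens, returns the route to 15.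

**Step 12.** Acid set free locally may open the cyclopropane with capture by the phenol oxygen. With excess bromine, ipso attack may also take place at the alkyl-bearing C6', or ring bromination may outrun the decarboxylation. Fallback: decarboxylation and halogenation are separated and no hydrogen bromide is generated. From 19, protodecarboxylation with catalytic Ag2CO3 in DMSO at 120 °C (the acid has the ortho substituent this reaction needs) gives 2-[(1S,2R,5R)-1,2-dimethylbicyclo[3.1.0]hexan-2-yl]-5-methylphenol F9. One equivalent of NBS in MeCN at 0 °C brominates para to the hydroxyl to give 4-bromo-2-[(1S,2R,5R)-1,2-dimethylbicyclo[3.1.0]hexan-2-yl]-5-methylphenol F10. A second equivalent of NBS with catalytic i-Pr2NH in CH2Cl2 brominates the remaining ortho position and returns the route to 20.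

## Further compounds

F1 | step 9 | methyl 5-[(1S,2R,5R)-1,2-dimethylbicyclo[3.1.0]hexan-2-yl]-4-methoxy-2-methylidenecyclohex-4-ene-1-carboxylate (mixture at C1 of the cyclohexene) | COC(=O)C1CC(=C(OC)CC1=C)[C@]2(C)CC[C@@H]3C[C@@]32C
F2 | step 3 | (1R)-2,3-dimethylcyclopent-2-en-1-ol | O[C@@H]1CCC(C)=C1C
F3 | step 3 | (1R)-2,3-dimethylcyclopent-2-en-1-yl pyridine-2-carboxylate | O=C(O[C@@H]1CCC(C)=C1C)c1ccccn1
F4 | step 3 | {[(1R)-1,2-dimethylcyclopent-2-en-1-yl]methyl}(dimethyl)(propan-2-yloxy)silane | CC(C)O[Si](C)(C)C[C@]1(C)CCC=C1C
F5 | step 4 | [(1R)-1,2-dimethylcyclopent-2-en-1-yl]methyl 2-diazoacetate | [N-]=[N+]=CC(=O)OC[C@]1(C)CCC=C1C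
F6 | step 4 | δ-lactone of 6-endo-carboxy-2-(hydroxymethyl)-1,2-dimethylbicyclo[3.1.0]hexane (C1, C2, C5 as in 6) | O=C1OC[C@]2(C)CC[C@@H]3[C@H]1[C@@]32C
F7 | step 4 | lactol from reduction of F6 (mixture at the hemiacetal carbon) | OC1OC[C@]2(C)CC[C@@H]3[C@H]1[C@@]32C
F8 | step 8 | 2-[(1S,2R,5R)-1,2-dimethylbicyclo[3.1.0]hexan-2-yl]-3-methoxybut-3-en-2-ol (mixture at the carbinol carbon) | C=C(OC)C(C)(O)[C@]1(C)CC[C@@H]2C[C@@]21C
F9 | step 12 | 2-[(1S,2R,5R)-1,2-dimethylbicyclo[3.1.0]hexan-2-yl]-5-methylphenol | Cc1ccc(c(O)c1)[C@]2(C)CC[C@@H]3C[C@@]32C
F10 | step 12 | 4-bromo-2-[(1S,2R,5R)-1,2-dimethylbicyclo[3.1.0]hexan-2-yl]-5-methylphenol | Cc1cc(O)c(cc1Br)[C@]2(C)CC[C@@H]3C[C@@]32C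
A1 | alternative 1 | 1-methylcyclopropene | CC1=CC1
A2 | alternative 1 | ethynyltrimethylsilane | C#C[Si](C)(C)C
A3 | alternative 1 | (1S,5S)-1-methyl-3-(trimethylsilyl)bicyclo[3.1.0]hex-3-en-2-one | C[Si](C)(C)C1=C[C@@H]2C[C@]2(C)C1=O
A4 | alternative 2 | 2-[(1R)-1,2-dimethylcyclohexa-2,5-dien-1-yl]-1-methoxy-5-methylbenzene | COc1cc(C)ccc1[C@]2(C)C=CCC=C2C
A5 | alternative 2 | 2-[(1S,2R,5S)-1,2-dimethylbicyclo[3.1.0]hex-3-en-2-yl]-1-methoxy-5-methylbenzene | COc1cc(C)ccc1[C@]2(C)C=C[C@@H]3C[C@@]32C
A6 | alternative 3 | 1-methoxy-5-methyl-2-[(3R)-3-methylhept-6-en-1-yn-3-yl]benzene | COc1cc(C)ccc1[C@](C#C)(C)CCC=C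
A7 | alternative 3 | (1R,2S,5R)-2-(2-methoxy-4-methylphenyl)-2-methylbicyclo[3.1.0]hexane-1-carbaldehyde | COc1cc(C)ccc1[C@]2(C)CC[C@@H]3C[C@@]32C=O
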